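**Plan**
- Retrosynthesis cuts no C–C bond: the C20 aldehyde and C19 acetate are traced to a 19,20-epoxy acetal, whose C20–O19 bond is cut to give the C19 alcohol and intact C20 methyl of andrograpanin. Re-adding the C3 and C14 oxygens leads to andrographolide.
- Forward: decalin and butenolide come ready-made. C14–O is removed by SN2′ hydride delivery and C3–O by radical cleavage of the 3,19-thionocarbonate. The only ring closed is the temporary oxane O19–C19–C4–C5–C10–C20, later reopened as a dithiane so that O19 can be acetylated.
- Enabling feature: on ring A of the trans-decalin, the C4 hydroxymethyl (C19) and the C10 methyl (C20) are both axial on the α face, 1,3 to each other across C5. A C19 alkoxy radical therefore sits within reach of a C20–H.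
- C20 is taken to the acetal level in the same flask, because a plain 19,20-ether would leave two O–CH2 groups that could not be told apart afterwards.
- The C8=C17 alkene is masked as its epoxide for the iodine step only.
- Stereochemistry: C4, C5, C9 and C10 are carried unchanged from andrographolide; the C8 epoxide and C20 acetal centres are temporary.

Key step: step 7

Remark: ent-labdane numbering is used (C19 = CH2O on C4, C20 = carbon on C10, C17 = exocyclic methylene; β = face of H5 and H9). The epoxide is drawn as the expected 8β isomer and the acetal carbon C20 without configuration; neither centre reaches the target.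

**Step 1**
Reactants: 1 andrographolide; 2 2,2-dimethoxypropane
Product: 3 3,19-O-isopropylidene-andrographolide
Conditions: Me2C(OMe)2, PPTS (cat.), toluene/DMSO, 80 °C
Reagents that add atoms: 2,2-dimethoxypropane, COC(C)(C)OC
Why: Acid-catalysed transacetalisation (acetonide formation) picks out the cis-related 3-OH/C19-OH 1,3-diol, closes a six-membered dioxane and leaves the allylic 14-OH as the only free hydroxyl; no stereocentre changes.

**Step 2**
Reactants: 3 3,19-O-isopropylidene-andrographolide; 4 acetic anhydride
Product: 5 14-O-acetyl-3,19-O-isopropylidene-andrographolide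
Conditions: Ac2O (neat), 140 °C, 1 h
Reagents that add atoms: acetic anhydride, CC(=O)OC(C)=O
Why: Acetylation of the one remaining (secondary allylic) hydroxyl under base-free conditions turns O14 into a leaving group without triggering 1,4-elimination; C14 keeps its configuration.

**Step 3**
Reactants: 5 14-O-acetyl-3,19-O-isopropylidene-andrographolide
Product: 7 14-deoxyandrographolide, via 14-deoxy acetonide 6 (not isolated)
Conditions: NaBH4, THF/MeOH, 0 °C; then AcOH/H2O (7:3), rt
Reagents that add atoms: none
Why: SN2′-type reductive transposition, in which borohydride adds in a conjugate sense to C12 of the alkylidene lactone and the lactone enolate expels the C14 acetate (E1cB), places the double bond at C13=C14 inside the ring and erases the C14 stereocentre, after which the aqueous acetic acid quench hydrolyses the acetonide.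

**Step 4**
Reactants: 7 14-deoxyandrographolide; 8 1,1'-thiocarbonyldiimidazole
Product: 9 14-deoxyandrographolide 3,19-cyclic thionocarbonate
Conditions: Im2C=S, DMAP (cat.), toluene, 90 °C
Reagents that add atoms: 1,1'-thiocarbonyldiimidazole, S=C(n1ccnc1)n1ccnc1
Why: Thiocarbonyl transfer to the same 1,3-diol closes a six-membered cyclic thionocarbonate, which arms C3–O for radical cleavage without separate protection of O19; no stereocentre changes.

**Step 5**
Reactants: 9 14-deoxyandrographolide 3,19-cyclic thionocarbonate
Product: 11 andrograpanin (19-hydroxy-ent-labda-8(17),13-dien-16,15-olide), via stannyl thiocarbonate 10 (not isolated)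
Conditions: Bu3SnH, AIBN (cat.), toluene, 110 °C; then AcOH, wet THF, rt
Reagents that add atoms: none
Why: Barton–McCombie deoxygenation of a diol thionocarbonate, in which the stannyl radical adds to sulfur, the ring opens at C3–O because that releases the secondary rather than the neopentyl primary radical, tin hydride reduces C3 to CH2 (the stereocentre disappears) and acetic acid cleaves the Sn–S bond so that the thiocarbonic half-ester on O19 loses COS.

**Step 6**
Reactants: 11 andrograpanin; 12 3-chloroperoxybenzoic acid
Product: 13 8β,17-epoxy-19-hydroxy-ent-labd-13-en-16,15-olide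
Conditions: mCPBA, NaHCO3, CH2Cl2, 0 °C
Reagents that add atoms: 3-chloroperoxybenzoic acid, O=C(OO)c1cccc(Cl)c1
Why: Prilezhaev epoxidation attacks the electron-rich 1,1-disubstituted C8=C17 bond and not the electron-poor butenolide, from the β face opposite the axial C20 methyl, which sets the temporary C8 centre; the epoxide hides the alkene from acetyl hypoiodite in step 7.

**Step 7**
Reactants: 13 8β,17-epoxy-19-hydroxy-ent-labd-13-en-16,15-olide; 14 (diacetoxyiodo)benzene
Product: 19 (20ξ)-20-acetoxy-8β,17:19,20-diepoxy-ent-labd-13-en-16,15-olide, via C19 hypoiodite 15 (not isolated), via 20-iodo alcohol 16 (not isolated), via 20,20-diiodo alcohol 17 (not isolated), via 20-iodo ether 18 (not isolated)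
Conditions: PhI(OAc)2 (3 equiv), I2 (1 equiv), NaHCO3, cyclohexane/CH2Cl2, hν (tungsten lamp), 30 °C
Reagents that add atoms: (diacetoxyiodo)benzene, CC(=O)OI(OC(C)=O)c1ccccc1
Why: Acetyl hypoiodite, made from PhI(OAc)2 and I2, turns O19–H into hypoiodite 15; light breaks the O–I bond and the C19 alkoxy radical takes a hydrogen from the C20 methyl through a seven-membered transition state (1,6-hydrogen transfer), after which iodine transfer to the C20 radical gives 16. With the oxidant in excess, 16 runs through the same cycle at the weaker C–H of its CH2I group to give the gem-diiodide 17, O19 then displaces one iodide in a 6-exo-tet closure that forms the C20–O bond and the oxane ring O19–C19–C4–C5–C10–C20 (18), and acetate replaces the second iodide through the oxocarbenium ion. The closest known reaction is the hypoiodite remote functionalisation (Suárez conditions) in its two-cycle form, by which an alcohol held next to an angular methyl group is converted into a cyclic hemiacetal derivative. The acetal carbon C20 is the only new stereocentre; nothing in the substrate needs to control it, the anomeric effect should favour an axial acetoxy group, and step 9 erases it. The selectivity needed is abstraction at C20 in preference to the δ-hydrogens on C2 and C6 and to β-scission with loss of formaldehyde; it rests on the trans-decalin, which holds C19 and C20 syn-axial on C4 and C10 so that a freely rotating methyl hydrogen can point straight at the oxygen at close range, a geometry the ring hydrogens cannot reach. Because the ring closes only after the second iodine is in place, C20 and not C19 carries the aldehyde oxidation level, so the two O–CH2 groups of a plain 19,20-ether never have to be told apart.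

**Step 8**
Reactants: 19 (20ξ)-20-acetoxy-8β,17:19,20-diepoxy-ent-labd-13-en-16,15-olide
Product: 21 (20ξ)-20-acetoxy-19,20-epoxy-ent-labda-8(17),13-dien-16,15-olide, via iodohydrin 20 (not isolated)
Conditions: Zn, NaI, NaOAc, AcOH, rt
Reagents that add atoms: none
Why: Reductive epoxide deoxygenation through the iodohydrin, in which iodide opens the spiro-epoxide at the primary C17 and zinc reduces the β-iodo alcohol with loss of the C8 oxygen, restores the exocyclic alkene and removes the temporary C8 centre, while buffered acetic acid should leave the anomeric acetate and the butenolide untouched.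

**Step 9**
Reactants: 21 (20ξ)-20-acetoxy-19,20-epoxy-ent-labda-8(17),13-dien-16,15-olide; 22 propane-1,3-dithiol
Product: 24 20-(1,3-dithian-2-yl) alcohol, i.e. 19-hydroxy-ent-labda-8(17),13-dien-16,15-olide with C20 as the dithiane carbon, via ring monothioacetal 23 (not isolated)
Conditions: HS(CH2)3SH, BF3·OEt2, CH2Cl2, −40 to 0 °C
Reagents that add atoms: propane-1,3-dithiol, SCCCS
Why: Lewis-acid dithioacetalisation, in which BF3 ionises the anomeric acetate, sulfur captures the oxocarbenium ion and the ring O,S-acetal reopens through the thionium ion to the stable 1,3-dithiane, erases the C20 acetal centre and releases O19–H, as in the conversion of pyranoses into open-chain dithioacetals.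

**Step 10**
Reactants: 24 20-(1,3-dithian-2-yl) alcohol; 4 acetic anhydride
Product: 25 19-acetoxy-20-(1,3-dithian-2-yl) compound
Conditions: Ac2O, pyridine, DMAP (cat.), CH2Cl2, rt
Reagents that add atoms: acetic anhydride, CC(=O)OC(C)=O
Why: DMAP-catalysed acetylation of the only hydroxyl present; the dithiane holds C20 in the open form, so the acetate can only end on O19.

**Step 11**
Reactants: 25 19-acetoxy-20-(1,3-dithian-2-yl) compound; 26 water
Product: 27 19-acetoxy-20-oxo-ent-labda-8(17),13-dien-16,15-olide (target)
Conditions: PhI(OCOCF3)2, NaHCO3, MeCN/H2O (9:1), 0 °C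
Reagents that add atoms: water, O
Why: Iodine(III)-mediated oxidative dithiane hydrolysis oxidises sulfur far faster than the alkene, water adds to the thionium ion, and the aldehyde on the quaternary C10 can neither enolise nor epimerise, so C4, C5, C9 and C10 arrive as in andrographolide.

**Compound list**
1 | andrographolide | C=C1CC[C@@H]2[C@](C)(CO)[C@H](O)CC[C@@]2(C)[C@@H]1C/C=C/3\[C@@H](COC3=O)O | starting material
2 | 2,2-dimethoxypropane | COC(C)(C)OC | starting material
3 | 3,19-O-isopropylidene-andrographolide | C=C1CC[C@@H]2[C@](C)(COC(C)(C)O4)[C@H]4CC[C@@]2(C)[C@@H]1C/C=C/3\[C@@H](COC3=O)O | intermediate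
4 | acetic anhydride | CC(=O)OC(C)=O | starting material
5 | 14-O-acetyl-3,19-O-isopropylidene-andrographolide | C=C1CC[C@@H]2[C@](C)(COC(C)(C)O4)[C@H]4CC[C@@]2(C)[C@@H]1C/C=C/3\[C@@H](COC3=O)OC(C)=O | intermediate
6 | 14-deoxy-3,19-O-isopropylidene-andrographolide (formed in the flask) | C=C1CC[C@@H]2[C@](C)(COC(C)(C)O4)[C@H]4CC[C@@]2(C)[C@@H]1CCC1=CCOC1=O | intermediate
7 | 14-deoxyandrographolide (3α,19-dihydroxy-ent-labda-8(17),13-dien-16,15-olide) | C=C1CC[C@@H]2[C@](C)(CO)[C@H](O)CC[C@@]2(C)[C@@H]1CCC1=CCOC1=O | intermediate
8 | 1,1'-thiocarbonyldiimidazole | S=C(n1ccnc1)n1ccnc1 | starting material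
9 | 14-deoxyandrographolide 3,19-cyclic thionocarbonate | C=C1CC[C@@H]2[C@](C)(COC(=S)O4)[C@H]4CC[C@@]2(C)[C@@H]1CCC1=CCOC1=O | intermediate
10 | andrograpanin 19-O-[(tributylstannylsulfanyl)carbonyl] derivative (formed in the flask) | C=C1CC[C@@H]2[C@](C)(COC(=O)S[Sn](CCCC)(CCCC)CCCC)CCC[C@@]2(C)[C@@H]1CCC1=CCOC1=O | intermediate
11 | andrograpanin (19-hydroxy-ent-labda-8(17),13-dien-16,15-olide) | C=C1CC[C@@H]2[C@](C)(CO)CCC[C@@]2(C)[C@@H]1CCC1=CCOC1=O | intermediate
12 | 3-chloroperoxybenzoic acid | O=C(OO)c1cccc(Cl)c1 | starting material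
13 | 8β,17-epoxy-19-hydroxy-ent-labd-13-en-16,15-olide | C1O[C@]12CC[C@@H]3[C@](C)(CO)CCC[C@@]3(C)[C@@H]2CCC2=CCOC2=O | intermediate
14 | (diacetoxyiodo)benzene | CC(=O)OI(OC(C)=O)c1ccccc1 | starting material
15 | C19 hypoiodite of 13 (formed in the flask) | C1O[C@]12CC[C@@H]3[C@](C)(COI)CCC[C@@]3(C)[C@@H]2CCC2=CCOC2=O | intermediate
16 | 20-iodo derivative of 13 (formed in the flask) | C1O[C@]12CC[C@@H]3[C@](C)(CO)CCC[C@@]3(CI)[C@@H]2CCC2=CCOC2=O | intermediate
17 | 20,20-diiodo derivative of 13 (formed in the flask) | C1O[C@]12CC[C@@H]3[C@](C)(CO)CCC[C@@]3(C(I)I)[C@@H]2CCC2=CCOC2=O | intermediate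
18 | (20ξ)-20-iodo-8β,17:19,20-diepoxy-ent-labd-13-en-16,15-olide (formed in the flask) | C1O[C@]12CC[C@@H]3[C@](C)(CO5)CCC[C@@]3(C5I)[C@@H]2CCC2=CCOC2=O | intermediate
19 | (20ξ)-20-acetoxy-8β,17:19,20-diepoxy-ent-labd-13-en-16,15-olide | C1O[C@]12CC[C@@H]3[C@](C)(CO5)CCC[C@@]3(C5OC(C)=O)[C@@H]2CCC2=CCOC2=O | intermediate
20 | (20ξ)-20-acetoxy-19,20-epoxy-8β-hydroxy-17-iodo-ent-labd-13-en-16,15-olide (formed in the flask) | IC[C@]1(O)CC[C@@H]2[C@](C)(CO5)CCC[C@@]2(C5OC(C)=O)[C@@H]1CCC1=CCOC1=O | intermediate
21 | (20ξ)-20-acetoxy-19,20-epoxy-ent-labda-8(17),13-dien-16,15-olide | C=C1CC[C@@H]2[C@](C)(CO5)CCC[C@@]2(C5OC(C)=O)[C@@H]1CCC1=CCOC1=O | intermediate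
22 | propane-1,3-dithiol | SCCCS | starting material
23 | (20ξ)-19,20-epoxy-20-(3-sulfanylpropylsulfanyl)-ent-labda-8(17),13-dien-16,15-olide (formed in the flask) | C=C1CC[C@@H]2[C@](C)(CO5)CCC[C@@]2(C5SCCCS)[C@@H]1CCC1=CCOC1=O | intermediate
24 | 19-hydroxy-ent-labda-8(17),13-dien-16,15-olide with C20 as 1,3-dithian-2-yl | C=C1CC[C@@H]2[C@](C)(CO)CCC[C@@]2(C3SCCCS3)[C@@H]1CCC1=CCOC1=O | intermediate
25 | 19-acetoxy-ent-labda-8(17),13-dien-16,15-olide with C20 as 1,3-dithian-2-yl | C=C1CC[C@@H]2[C@](C)(COC(C)=O)CCC[C@@]2(C3SCCCS3)[C@@H]1CCC1=CCOC1=O | intermediate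
26 | water | O | starting material
27 | 19-acetoxy-20-oxo-ent-labda-8(17),13-dien-16,15-olide (CNP0109410.1) | C=C1CC[C@@H]2[C@](C)(COC(C)=O)CCC[C@@]2(C=O)[C@@H]1CCC1=CCOC1=O | target

**Step count**
Total: 11 steps. Longest linear sequence: 11 steps (1 to 27); the route is fully linear.

**Steps most likely to fail**

Step 7. Three processes can defeat the step:
- Hydrogen abstraction at C2/C6 or loss of formaldehyde instead of attack on C20.
- Ring closure at the mono-iodide stage, which stops C20 at the ether level, or an incomplete second cycle that leaves a mixture of oxidation levels.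
- Opening of the epoxide mask by acetyl hypoiodite or acetic acid.

The fallback replaces iodine by nitric oxide as the radical trap. It sets out from 11 and comes back at 21, so steps 6–8 fall away. Exchange of the C19 hydroxyl with tert-butyl nitrite should give andrograpanin 19-nitrite F1. Barton nitrite photolysis (350 nm, benzene, rt, then warm 2-propanol to tautomerise the nitroso dimer) should place nitrogen on C20 and give the 19-hydroxy 20-oxime F2. This reaches the aldehyde oxidation level in one radical event, and the alkene can stay free because no electrophilic halogen is present. Buffered TiCl3 (NH4OAc, aqueous dioxane, rt) should cleave the oxime, and the hydroxy aldehyde closes to the 19,20-epoxy-20-ol lactol F3. Ac2O/pyridine then gives 21. The photolysis uses the same alkoxy radical, so on small scale it also serves as an early test of the C20 versus C2/C6 preference.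

Step 9. Acid-promoted migration of the 8(17) double bond into the ring, or addition of thiol to it, may outrun the slow opening of the hindered neopentyl acetal. The fallback avoids both acid and sulfur; it sets out from 21 and comes back at 27. NaBH4 with catalytic K2CO3 in MeOH at 0 °C should remove the anomeric acetate (the lactol released is F3 of the preceding fallback) and reduce the open hydroxy aldehyde to the 19,20-diol F4. One equivalent of Ac2O with 2,4,6-collidine (CH2Cl2, −20 °C) should acetylate the C19 hydroxyl, which sits on the periphery of ring A, ahead of the angular C20 hydroxyl, giving the 19-acetoxy-20-ol F5. Dess–Martin periodinane with NaHCO3 (CH2Cl2, rt) then gives 27.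

Step 5. The dioxanyl radical may open slowly or towards C19, or the thiocarbonate residue may stay on O19. The fallback separates protection and deoxygenation; it sets out from 7 and comes back at 11. TBSCl/imidazole (DMF, 0 °C) should silylate the primary C19 hydroxyl to give 19-O-TBS-14-deoxyandrographolide F6. PhOC(S)Cl with DMAP/pyridine (CH2Cl2, rt) gives the 3-O-phenoxythiocarbonyl derivative F7. Bu3SnH/AIBN (toluene, 100 °C) should give 19-O-TBS-andrograpanin F8, and HF·pyridine (THF, 0 °C) returns 11.

**Further compounds**
F1 | step 7 | andrograpanin 19-nitrite | C=C1CC[C@@H]2[C@](C)(CON=O)CCC[C@@]2(C)[C@@H]1CCC1=CCOC1=O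
F2 | step 7 | 19-hydroxy-20-(hydroxyimino)-ent-labda-8(17),13-dien-16,15-olide (E-oxime) | C=C1CC[C@@H]2[C@](C)(CO)CCC[C@@]2(/C=N/O)[C@@H]1CCC1=CCOC1=O
F3 | step 7 | (20ξ)-19,20-epoxy-20-hydroxy-ent-labda-8(17),13-dien-16,15-olide (lactol) | C=C1CC[C@@H]2[C@](C)(CO5)CCC[C@@]2(C5O)[C@@H]1CCC1=CCOC1=O
F4 | step 9 | 19,20-dihydroxy-ent-labda-8(17),13-dien-16,15-olide | C=C1CC[C@@H]2[C@](C)(CO)CCC[C@@]2(CO)[C@@H]1CCC1=CCOC1=O
F5 | step 9 | 19-acetoxy-20-hydroxy-ent-labda-8(17),13-dien-16,15-olide | C=C1CC[C@@H]2[C@](C)(COC(C)=O)CCC[C@@]2(CO)[C@@H]1CCC1=CCOC1=O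
F6 | step 5 | 19-O-(tert-butyldimethylsilyl)-14-deoxyandrographolide | C=C1CC[C@@H]2[C@](C)(CO[Si](C)(C)C(C)(C)C)[C@H](O)CC[C@@]2(C)[C@@H]1CCC1=CCOC1=O
F7 | step 5 | 19-O-(tert-butyldimethylsilyl)-3-O-(phenoxythiocarbonyl)-14-deoxyandrographolide | C=C1CC[C@@H]2[C@](C)(CO[Si](C)(C)C(C)(C)C)[C@H](OC(=S)Oc3ccccc3)CC[C@@]2(C)[C@@H]1CCC1=CCOC1=O
F8 | step 5 | 19-O-(tert-butyldimethylsilyl)-andrograpanin | C=C1CC[C@@H]2[C@](C)(CO[Si](C)(C)C(C)(C)C)CCC[C@@]2(C)[C@@H]1CCC1=CCOC1=O
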